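**Strategy.** The route rests on disconnecting the bond between furan C4 (the β-carbon flanked by C3–H and C5–H) and the acyloxy-bearing side-chain carbon C1′. The key step exploits the fact that this lone stereocentre is a secondary carbinol carbon sitting directly on a furan β-position that electrophiles cannot reach but bromine–metal exchange can. The complete 2-aryl-4-bromofuran is converted into a mixed furyl(ethyl)zinc and transferred, under (+)-MIB catalysis, to the Re face of 4-methylpent-3-enal. One operation thus joins the two halves and sets the (S)-configuration. The precursor pair is a bis-TIPS-protected 4-bromo-2-(2,5-dihydroxyphenyl)furan and the C6 aldehyde; esterification and desilylation finish.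

Key step: step 4

Remark: the stereocentre is read as (S) (CIP order O > furan C4 > CH2 > H). The facial sense of the amino-alcohol catalyst is assigned by analogy with dialkylzinc additions and would be checked on 10 by MTPA-ester analysis. 2,4-Dibromofuran is taken as a purchasable building block; (+)-MIB is bought or made from (1S)-(−)-camphor.

**Step 1**
Reactants: 1 2-bromobenzene-1,4-diol
Product: 2 2-bromo-1,4-bis(triisopropylsilyloxy)benzene
Conditions: TIPSCl (2.5 equiv), imidazole (5 equiv), DMF, rt → 50 °C, N2
Reagents that add atoms: triisopropylsilyl chloride (TIPSCl), CC(C)[Si](Cl)(C(C)C)C(C)C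
Why: Imidazole-mediated O-silylation (silyl ether protection) of both phenols, TIPS being chosen because its aryl ethers should survive the aqueous base of step 2 and n-BuLi at −78 °C in step 4 yet still fall to fluoride at the end.

**Step 2**
Reactants: 2 2-bromo-1,4-bis(triisopropylsilyloxy)benzene; 3 2,4-dibromofuran
Product: 5 4-bromo-2-[2,5-bis(triisopropylsilyloxy)phenyl]furan, via aryl pinacol boronate 4 (not isolated)
Conditions: B2pin2 (1.05 equiv), KOAc, Pd(dppf)Cl2·CH2Cl2 (5 mol %), dioxane, 90 °C; then 3 (1.5 equiv), aq K3PO4, 70 °C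
Reagents that add atoms: none
Why: Miyaura borylation followed in the same pot by Suzuki–Miyaura coupling, in which oxidative addition to 2,4-dibromofuran is faster at the C2–Br bond next to oxygen than at the β C4–Br bond, so mono-arylation at C2 should leave the C4 bromide as the handle for the key step.

**Step 3**
Reactants: 6 4-methylpent-3-en-1-ol
Product: 7 4-methylpent-3-enal
Conditions: Dess–Martin periodinane (1.2 equiv), NaHCO3, CH2Cl2, 0 °C → rt; pentane work-up, careful concentration, used at once
Reagents that add atoms: none
Why: Dess–Martin oxidation under bicarbonate buffer is near-neutral and stops at the aldehyde, which should limit migration of the β,γ-double bond into conjugation.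

**Step 4**
Reactants: 5 4-bromo-2-[2,5-bis(triisopropylsilyloxy)phenyl]furan; 7 4-methylpent-3-enal
Product: 10 (S)-1-{5-[2,5-bis(triisopropylsilyloxy)phenyl]furan-3-yl}-4-methylpent-3-en-1-ol, via furan-3-yllithium 8 (not isolated), via furyl(ethyl)zinc 9 (not isolated)
Conditions: n-BuLi (1.0 equiv), t-BuOMe, −78 °C; EtZnCl (from Et2Zn + ZnCl2), −78 → 0 °C; TEEDA (0.8 equiv), toluene; (+)-MIB (10 mol %); then 7 (1.2 equiv, slow addition), 0 °C; aq NH4Cl
Reagents that add atoms: none
Why: Bromine–lithium exchange at −78 °C is regiospecific for C4 of the furan, and immediate transmetallation to ethylzinc chloride freezes the metal at that β-carbon as the mixed furyl(ethyl)zinc 9, from which the sp2 furyl group transfers far faster than ethyl. The zinc amino-alkoxide formed from (+)-MIB binds one molecule of 9 and the aldehyde in a bimetallic, six-membered chair-like transition state, so the furyl group is delivered intramolecularly to one carbonyl face (ligand-accelerated catalysis). The closest known reaction type is the amino-alcohol-catalysed asymmetric addition of mixed aryl(alkyl)- and heteroaryl(alkyl)zinc reagents to aldehydes, including furyl and thienyl transfer. No ring is closed. The single new stereocentre is under catalyst control: (+)-MIB, the antipode of the ligand that directs attack to the Si face, should deliver the furyl group to the Re face of 7 and give the (S)-carbinol. The step needs positional fidelity of the metal (secured by low-temperature exchange and prompt transmetallation), suppression of the racemic LiCl-promoted background (secured by sequestering LiCl with TEEDA) and survival of the β,γ-unsaturated aldehyde (secured by the weakly basic, mildly Lewis-acidic zinc medium and slow addition at 0 °C).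

**Step 5**
Reactants: 10 (S)-1-{5-[2,5-bis(triisopropylsilyloxy)phenyl]furan-3-yl}-4-methylpent-3-en-1-ol; 11 3-methylbut-2-enoic acid
Product: 12 (S)-1-{5-[2,5-bis(triisopropylsilyloxy)phenyl]furan-3-yl}-4-methylpent-3-enyl 3-methylbut-2-enoate
Conditions: 11 (1.5 equiv), DCC (1.5 equiv), DMAP (0.2 equiv), CH2Cl2, 0 °C → rt
Reagents that add atoms: none
Why: Steglich esterification acylates the secondary furyl carbinol on oxygen without touching the C–O bond of the stereocentre, and avoids the acid chloride/amine conditions that deconjugate senecioyl units through a vinylketene.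

**Step 6**
Reactants: 12 (S)-1-{5-[2,5-bis(triisopropylsilyloxy)phenyl]furan-3-yl}-4-methylpent-3-enyl 3-methylbut-2-enoate
Product: 13 (S)-1-[5-(2,5-dihydroxyphenyl)furan-3-yl]-4-methylpent-3-enyl 3-methylbut-2-enoate
Conditions: TBAF (2.5 equiv), AcOH (2.5 equiv), degassed THF, 0 °C, Ar; pH 7 buffer work-up under Ar
Reagents that add atoms: none
Why: Fluoride-induced cleavage of both aryl silyl ethers (desilylation), buffered with acetic acid so that the senecioate ester, the ionisable furylmethyl C–O bond and the prenyl alkene should remain untouched, with oxygen excluded because the free hydroquinone is easily oxidised.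

**Compound list**
1 | 2-bromobenzene-1,4-diol (bromohydroquinone) | Oc1ccc(O)c(Br)c1 | starting material
2 | 2-bromo-1,4-bis(triisopropylsilyloxy)benzene | CC(C)[Si](C(C)C)(C(C)C)Oc1ccc(O[Si](C(C)C)(C(C)C)C(C)C)c(Br)c1 | intermediate
3 | 2,4-dibromofuran | Brc1cc(Br)co1 | starting material
4 | 2-[2,5-bis(triisopropylsilyloxy)phenyl]-4,4,5,5-tetramethyl-1,3,2-dioxaborolane | CC(C)[Si](C(C)C)(C(C)C)Oc1ccc(O[Si](C(C)C)(C(C)C)C(C)C)c(B2OC(C)(C)C(C)(C)O2)c1 | intermediate
5 | 4-bromo-2-[2,5-bis(triisopropylsilyloxy)phenyl]furan | CC(C)[Si](C(C)C)(C(C)C)Oc1ccc(O[Si](C(C)C)(C(C)C)C(C)C)c(-c2cc(Br)co2)c1 | intermediate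
6 | 4-methylpent-3-en-1-ol | CC(C)=CCCO | starting material
7 | 4-methylpent-3-enal | CC(C)=CCC=O | intermediate
8 | {5-[2,5-bis(triisopropylsilyloxy)phenyl]furan-3-yl}lithium | CC(C)[Si](C(C)C)(C(C)C)Oc1ccc(O[Si](C(C)C)(C(C)C)C(C)C)c(-c2cc([Li])co2)c1 | intermediate
9 | ethyl{5-[2,5-bis(triisopropylsilyloxy)phenyl]furan-3-yl}zinc | CC[Zn]c1coc(-c2cc(O[Si](C(C)C)(C(C)C)C(C)C)ccc2O[Si](C(C)C)(C(C)C)C(C)C)c1 | intermediate
10 | (S)-1-{5-[2,5-bis(triisopropylsilyloxy)phenyl]furan-3-yl}-4-methylpent-3-en-1-ol | CC(C)=CC[C@H](O)c1coc(-c2cc(O[Si](C(C)C)(C(C)C)C(C)C)ccc2O[Si](C(C)C)(C(C)C)C(C)C)c1 | intermediate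
11 | 3-methylbut-2-enoic acid (senecioic acid) | CC(C)=CC(=O)O | starting material
12 | (S)-1-{5-[2,5-bis(triisopropylsilyloxy)phenyl]furan-3-yl}-4-methylpent-3-enyl 3-methylbut-2-enoate | CC(C)=CC[C@H](OC(=O)C=C(C)C)c1coc(-c2cc(O[Si](C(C)C)(C(C)C)C(C)C)ccc2O[Si](C(C)C)(C(C)C)C(C)C)c1 | intermediate
13 | (S)-1-[5-(2,5-dihydroxyphenyl)furan-3-yl]-4-methylpent-3-enyl 3-methylbut-2-enoate | CC(C)=CC[C@H](OC(=O)C=C(C)C)c1coc(-c2cc(O)ccc2O)c1 | target

**Total step count:** 6. **Longest linear sequence:** 5 (steps 1, 2, 4, 5, 6).

**Steps most likely to fail**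

1. Step 4 (key step). What may go wrong: erosion of enantioselectivity by uncatalysed or lithium-salt-promoted addition to an unhindered linear aldehyde, drift of the metal from C4 to C5 of the furan before transmetallation, competing ethyl transfer, and enolisation or double-bond migration of the aldehyde. The fallback is a reagent-controlled lithiation–borylation that forms the same bond without any aldehyde; it sets out from 5 and 6 and comes back at 10. Bromide 5 is converted through 8 (n-BuLi, −78 °C) with 2-isopropoxy-4,4,5,5-tetramethyl-1,3,2-dioxaborolane into the furan-3-yl pinacol boronate F1. Alcohol 6 is acylated with N,N-diisopropylcarbamoyl chloride to 4-methylpent-3-enyl N,N-diisopropylcarbamate F2. Deprotonation of F2 with s-BuLi/(+)-sparteine (Et2O, −78 °C) should give the configurationally stable (R)-α-lithiated carbamate F3, which captures F1 with retention to form the lithium boronate complex F4. On warming with MgBr2·OEt2 the furyl group should migrate from boron to carbon with inversion, expelling the carbamate, to give the (S)-secondary boronic ester F5. Oxidation with NaOH/H2O2 (retention) returns the route to 10.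

2. Step 2. What may go wrong: incomplete borylation of the hindered, electron-rich bromide, carry-over of diboron that borylates or homocouples the dibromofuran, loss of C2/C4 site-selectivity with double arylation, and partial desilylation in hot aqueous phosphate. The fallback couples first and silylates afterwards; it sets out from 3 and comes back at 5. Suzuki–Miyaura coupling of 3 with commercial 2,5-dimethoxyphenylboronic acid (Pd(PPh3)4, aq Na2CO3, DME, 80 °C) should give 4-bromo-2-(2,5-dimethoxyphenyl)furan F6. Demethylation with BBr3 (CH2Cl2, −78 → 0 °C) should give 2-(4-bromofuran-2-yl)benzene-1,4-diol F7, and silylation with TIPSCl/imidazole as in step 1 returns to 5.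

3. Step 3. What may go wrong: loss of the volatile aldehyde on concentration and migration of the double bond into conjugation during work-up or storage, so that the key step is fed impure electrophile. The fallback moves the side chain to the acid oxidation level and sets the stereocentre by reduction; it sets out from 5 and comes back at 10, bypassing steps 3 and 4. Commercial 4-methylpent-3-enoic acid is converted (CDI, MeNHOMe·HCl) into N-methoxy-N,4-dimethylpent-3-enamide F8. The furyllithium 8 generated from 5 is acylated by F8 to give 1-{5-[2,5-bis(triisopropylsilyloxy)phenyl]furan-3-yl}-4-methylpent-3-en-1-one F9. Corey–Bakshi–Shibata reduction of F9 with the (R)-oxazaborolidine and catecholborane at low temperature, the furyl ring acting as the large group, should return (S)-10.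

**Further compounds**
F1 | step 4 | 2-{5-[2,5-bis(triisopropylsilyloxy)phenyl]furan-3-yl}-4,4,5,5-tetramethyl-1,3,2-dioxaborolane | CC(C)[Si](C(C)C)(C(C)C)Oc1ccc(O[Si](C(C)C)(C(C)C)C(C)C)c(-c2cc(B3OC(C)(C)C(C)(C)O3)co2)c1
F2 | step 4 | 4-methylpent-3-enyl N,N-diisopropylcarbamate | CC(C)=CCCOC(=O)N(C(C)C)C(C)C
F3 | step 4 | (R)-1-lithio-4-methylpent-3-enyl N,N-diisopropylcarbamate | CC(C)=CC[C@@H]([Li])OC(=O)N(C(C)C)C(C)C
F4 | step 4 | lithium boronate complex of F3 with F1 | CC(C)=CC[C@H](OC(=O)N(C(C)C)C(C)C)[B-]1(OC(C)(C)C(C)(C)O1)c1coc(-c2cc(O[Si](C(C)C)(C(C)C)C(C)C)ccc2O[Si](C(C)C)(C(C)C)C(C)C)c1.[Li+]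
F5 | step 4 | 2-[(S)-1-{5-[2,5-bis(triisopropylsilyloxy)phenyl]furan-3-yl}-4-methylpent-3-enyl]-4,4,5,5-tetramethyl-1,3,2-dioxaborolane | CC(C)=CC[C@H](B1OC(C)(C)C(C)(C)O1)c1coc(-c2cc(O[Si](C(C)C)(C(C)C)C(C)C)ccc2O[Si](C(C)C)(C(C)C)C(C)C)c1
F6 | step 2 | 4-bromo-2-(2,5-dimethoxyphenyl)furan | COc1ccc(OC)c(-c2cc(Br)co2)c1
F7 | step 2 | 2-(4-bromofuran-2-yl)benzene-1,4-diol | Oc1ccc(O)c(-c2cc(Br)co2)c1
F8 | step 3 | N-methoxy-N,4-dimethylpent-3-enamide | CC(C)=CCC(=O)N(C)OC
F9 | step 3 | 1-{5-[2,5-bis(triisopropylsilyloxy)phenyl]furan-3-yl}-4-methylpent-3-en-1-one | CC(C)=CCC(=O)c1coc(-c2cc(O[Si](C(C)C)(C(C)C)C(C)C)ccc2O[Si](C(C)C)(C(C)C)C(C)C)c1
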